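The target stalls.

common to all: gas 0.91 mM (held); free catalyst 0.2 mol%
- epsilon: starting material 2 mM; impurity 0.63 µM; temperature −20 °C; the very flask that is asked about, followed so far
- gamma: starting material 2 mM; impurity 0.32 µM; temperature −25 °C; run made earlier
- flask: starting material 2.0 mM; impurity 0.63 µM; temperature −20 °C; time 1.0 h

| epsilon: time / min | epsilon: target / % | gamma: time / min | gamma: target / % |
|---|---|---|---|
| 6.00 | 34.2 | 0.333 | 7.5 |
| 12.0 | 33.7 | 0.500 | 9.8 |
| 20.0 | 33.9 | 1.00 | 16.2 |
| 25.0 | 34.8 | 1.50 | 18.6 |
| 30.0 | 33.2 | 2.50 | 19.5 |
| 40.0 | 33.8 | 4.00 | 19.3 |

(readings scatter by 0.5 percentage points)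
- Wednesday's: at 1.0 h add free catalyst, 100% of the amount charged, then wait 2.0 h
- Sunday's: change nothing and wait 2.0 h more
- Tuesday's: at 1.0 h raise the temperature by 20 K, then wait 2.0 h
- Saturday's: at 1.0 h take out 90% of the target then present, then wait 2.0 h
- removed target is counted in
- at the start none of the gas is in solution
- additions bring no volume worth counting
* target, in percent of the starting material first charged, at 1.0 h
* which option adds most target ("none" when 2 percentage points or less is all one gets) (Wednesday's / Sunday's / Tuesday's / Saturday's / none)
* target present, with what was taken out counted in, in percent of the starting material first charged, after Sunday's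
* target present, with what was taken out counted in, in percent of the starting material first charged, after Saturday's

1. The epsilon run, which is the asked flask followed so far, stays flat from 6.00 min to 40.0 min at a mean of 33.9%. So the reckoning here puts this flask at that value at 1.0 h, and Sunday's adds nothing. The gamma run levels off at 19.4%.

2. Turned round, the question is what must be true for Saturday's to add target after the stall. The stall has to be a balance (thermodynamic control), with target still exchanging with the rest of the charge. The two runs change temperature and impurity together, so they leave the two unseparated; the reckoning below is a bet on a balance.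

3. The scale is the target odds, c(target) divided by the c of everything else from the charge: as read from the scattered plateaus, 0.514 in epsilon, against 0.241 in gamma. Odds of 1 are the symmetric case, the zero of the scale.

4. In Saturday's, the flask loses 30.5% of the charge as target, and on this bet what stays returns to the same odds. The reckoned total is 54.1%, a gain of 20 percentage points, which is more than the margin.

5. In Tuesday's, if temperature carries the step from gamma to epsilon, the rise repeats that step and gives odds of 10.7, or 91.5% target, which is more than Saturday's total. In Wednesday's, on the same bet, added catalyst leaves the balance where it stands. The reckoning therefore names Tuesday's.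

6. The forecast gives 33.9% now, 33.9% after Sunday's, 33.9% after Saturday's, and best none, on the ground that “waiting or removing target gains nothing”. It parts from this reckoning on Saturday's and on the best option.

The flask gives 33.8%, and Tuesday's is best, adding 44 points; Saturday's ends at 54.0%.

    starting material + coupling partner ⇌ target (K = 1800 M⁻¹, k = 893 M⁻¹ s⁻¹, Ea = 36.0 kJ mol⁻¹, ΔH = 28.0 kJ mol⁻¹)
    starting material + coupling partner ⇌ isomer of the product (K = 2420 M⁻¹, k = 459 M⁻¹ s⁻¹, Ea = 36.0 kJ mol⁻¹, ΔH = −67.0 kJ mol⁻¹)
    target + free catalyst ⇌ isomer of the product + free catalyst, rate k3*[free catalyst]*[target] forward; the back reaction follows from the equilibrium constant (k = 1010 M⁻¹ s⁻¹, Ea = 38.0 kJ mol⁻¹)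
    gas ⇌ coupling partner, rate k4*(csat - [coupling partner]) (kL = 0.0320 s⁻¹)
    free catalyst + impurity → spent catalyst (k = 1.35 × 10⁷ M⁻¹ s⁻¹, Ea = 17.0 kJ mol⁻¹)
    (constants at −20 °C)

At 60.0 min the flask holds 21% starting material, 33.8% target and 45.5% isomer of the product. With the removed part set aside, Saturday's flask returns to target odds of 0.512, against the 0.514 read from epsilon. Carried up to 5 °C, the odds step gives 22.7, while that neighbour flask stands at odds of 4.81, with 82.8% target.

Readings and results were computed for an exercise; the scatter is artificial.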